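Remark on the chemistry (assumption): ring B of the target is a tautomeric cyclic β-triketone; the tautomer of the given SMILES is used throughout, all enol tautomers are treated as one compound, and the target has no stereocentre.

## Structural features

The target 12 (C22H26O8) consists of a pentasubstituted benzene ring A (C1 butanoyl, C2 OH, C3 H, C4 OMe, C5 CH2, C6 OH) joined through a single methylene carbon to C6′ of ring B, a dearomatised 2′-acetyl-3′,5′-dihydroxy-4′,4′-dimethylcyclohexa-2′,5′-dien-1′-one (acetylfilicinic acid unit) whose C4′ is quaternary. There is no stereocentre, and ring B is a vinylogous acid that exists as rapidly exchanging enol tautomers. Fragile points are the bridge, which lies between a phenol and an enol and can cleave by retro-Michael loss of either ring in base or acid; ring B, which over-alkylates at C6′ and can lose its acetyl group under forcing conditions; and the electron-rich ring A, which is sensitive to oxidants. The real difficulty is regiochemical and chemoselective: the three oxygens of ring A differ only by one O-methyl that must end up para to the butanoyl group and ortho to the bridge, and two carbon nucleophiles of the same kind must be joined through one carbon without symmetrical dimers. The feature that the key step exploits is that ring A, with oxygen on C2, C4 and C6 and carbon substituents between them, is a folded 3,5,7-trioxo acid, and that the segment C6–C5–C4–C3–C2, with its methoxy group, its bridge substituent and both flanking oxygens, maps atom for atom onto C2–C3–C4–C5–C6 of a 3-substituted 4-methoxy-2-pyranone. The ring A bond C1–C6 is therefore formed last, by a Claisen-type recyclisation in which the side-chain methylene of the pyranone (future C1, already bearing the butanoyl carbonyl) acylates the unmasked lactone carbon (future C6). In one sentence, ring A is created in the final step by methoxide-induced opening and Claisen recyclisation of pyranone 10, which already carries ring B, the bridge, the methyl ether and the butanoyl chain; this does not describe the usual union of two preformed rings by a one-carbon electrophile.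

## Logic of the disconnections

12 to 10 (through 11). The ring A bond C1–C6 is cut, and the C2 oxygen is tied back to C6 as a lactone. The cut is made here because it turns a benzene with three differentiated oxygens into a pyranone whose three substituents each answer to a separate positional reactivity: electrophilic substitution at C3, a purchased 4-methyl ether, and lateral metalation at the 6-methyl group. The gain is that the para relationship of methyl ether and butanoyl group, the place of the bridge and the position of the acyl group all follow from connectivity; 12 and 10 are isomers, so no atoms are spent. The demand on the forward step is that C-acylation (Claisen) wins over aldol-type and O-cyclisation modes, and that ring B and the bridge survive methoxide.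

10 to 9 and 3. The bond between the bridge carbon and C6′ of ring B is cut. The bridge carbon is kept on the pyranone partner at the alcohol oxidation level, so that only 3 acts as a nucleophile and no free one-carbon electrophile is ever present that could dimerise 3. The gain is convergence to two pieces of about equal size. The demand is C-alkylation of 3 at its only ring CH rather than O-alkylation, without self-condensation through the enolisable keto side chain of 9.

9 to 6 and 7. The bond between the lateral methylene (pyranone C7) and the ketone carbon is cut. The 6-methyl group of a 4-methoxy-2-pyranone is a vinylogous ester α-position and can be metalated, so the butanoyl carbonyl and future ring A C1 are joined from a pyranone methyl group and a four-carbon acyl donor. The demand is formation of an O,C-dianion (the hydroxyl is carried free) and clean mono-acylation.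

6 to 5 to 4. The C3–CH2OH bond is cut, then the C3–Br bond. C3 is the carbon of 4 most reactive towards electrophiles, so a bromide placed there is the handle for transfer of a one-carbon hydroxymethyl unit. The demand is C3 selectivity in the halogenation (not C5, not the methyl group) and efficient transfer of the hydroxymethyl group at a hindered alkenyl position.

3 to 1 (through 2). Both C4′–CH3 bonds are cut. Double C-methylation at one ring carbon of the commercial acetophenone dearomatises it to ring B in a single operation. The demand is to stop at the geminal dimethyl stage.

## Other disconnections considered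

Alternative 1: cut both bonds of the bridge carbon (C5–CH2 and CH2–C6′). This is the first disconnection that comes to mind. The forward key step is one-carbon union of 3 with the preformed ring A ketone A1, using formaldehyde or a Mannich base of one partner. Both partners are carbon nucleophiles of similar reactivity, so the symmetrical products A2 (from two molecules of 3) and A3 (from two molecules of A1) are expected beside the cross product, and the alkaline conditions allow retro-Michael scrambling of whatever bridge has formed. In addition, A1 needs a regioselective mono-O-methylation of a trihydroxy ketone at the oxygen para to the acyl group. The chosen plan fixes the place of the methyl ether by connectivity and builds the bridge on a partner that cannot form a quinone methide.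

Alternative 2: cut ring B at C2′–C3′ and C5′–C6′. Ring B would be built last from the protected aryl butanone A4 and a dimethylmalonyl half-ester chloride, through keto ester A5. The forward key step is a Dieckmann-type Claisen cyclisation of A5 to the benzylated trione A6, followed by C-acetylation at C2′ and deprotection. This avoids any bridge-forming coupling, but it needs two phenol protections and several redox steps to turn an aldehyde carbon into the bridge. The butanoyl α-methylene competes with the methyl ketone in the enolisations, the acetyl group must be introduced late on a ring with several acidic sites, and the substitution pattern of ring A is still left to classical selective methylation and formylation. The count would be about twice that of the chosen plan.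

Alternative 3: cut the two C4′–CH3 bonds at the very end. The forward key step is dearomative geminal dimethylation of the fully aromatic diarylmethane A7. Ring A of A7 has its own free nucleophilic CH (C3) and two free phenols, so C- and O-methylation on the wrong ring is expected to compete. The methoxide medium is also the medium in which such bridges scramble, and A7 needs the same unsymmetrical one-carbon coupling as alternative 1. This gives no gain in simplicity.

Key step: step 6

## Steps

Step 1
Reactants: 1 2,4,6-trihydroxyacetophenone
Product: 3 2-acetyl-3,5-dihydroxy-4,4-dimethylcyclohexa-2,5-dien-1-one (acetylfilicinic acid), via 3-methyl-2,4,6-trihydroxyacetophenone 2 (not isolated)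
Conditions: NaOMe (3 equiv), MeI (2.2 equiv), MeOH, 0 °C to rt; then 1 M HCl
Reagents that add atoms: iodomethane, CI
Why: Dearomative C-alkylation of the phloroglucinol polyanion; the second methylation should occur at the already methylated carbon because this gives the stabilised cross-conjugated β-triketone enolate, and limiting iodomethane to about two equivalents should hold the reaction at the geminal dimethyl stage.

Step 2
Reactants: 4 4-methoxy-6-methyl-2H-pyran-2-one
Product: 5 3-bromo-4-methoxy-6-methyl-2H-pyran-2-one
Conditions: NBS (1.05 equiv), MeCN, rt, dark
Reagents that add atoms: N-bromosuccinimide, O=C1CCC(=O)N1Br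
Why: Electrophilic bromination at C3, which is the β-carbon of the 4-methoxy enol ether and the α-carbon of the lactone; the polar medium without light or initiator should suppress radical bromination of the 6-methyl group.

Step 3
Reactants: 5 3-bromo-4-methoxy-6-methyl-2H-pyran-2-one
Product: 6 3-(hydroxymethyl)-4-methoxy-6-methyl-2H-pyran-2-one
Conditions: Bu3SnCH2OH (1.3 equiv), Pd(PPh3)4 (5 mol %), 1,4-dioxane, 95 °C
Reagents that add atoms: (tributylstannyl)methanol, CCCC[Sn](CO)(CCCC)CCCC
Why: Stille coupling; zerovalent palladium should insert readily into the C3–Br bond α to the lactone carbonyl, and the oxygen-assisted hydroxymethyl group should transfer from tin in preference to butyl. The product is kept away from acid, since it is a π-activated alcohol.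

Step 4
Reactants: 6 3-(hydroxymethyl)-4-methoxy-6-methyl-2H-pyran-2-one, 7 N-methoxy-N-methylbutanamide
Product: 9 3-(hydroxymethyl)-4-methoxy-6-(2-oxopentyl)-2H-pyran-2-one, via O,C-dilithio derivative 8 (not isolated)
Conditions: LiN(iPr)2 (2.3 equiv), THF, −78 °C; then 7 (1.2 equiv), −78 to −30 °C; then AcOH
Reagents that add atoms: none
Why: Lateral (vinylogous) lithiation of the 6-methyl group followed by Claisen-type C-acylation with an N-methoxy-N-methylamide; the first equivalent of base gives the lithium alkoxide, which is too poor a leaving group to be expelled from the extended enolate, and chelation until work-up should secure mono-acylation.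

Step 5
Reactants: 9 3-(hydroxymethyl)-4-methoxy-6-(2-oxopentyl)-2H-pyran-2-one, 3 2-acetyl-3,5-dihydroxy-4,4-dimethylcyclohexa-2,5-dien-1-one
Product: 10 2-acetyl-3,5-dihydroxy-6-{[4-methoxy-2-oxo-6-(2-oxopentyl)-2H-pyran-3-yl]methyl}-4,4-dimethylcyclohexa-2,5-dien-1-one
Conditions: 3 (1.5 equiv), TsOH·H2O (10 mol %), 4 Å MS, MeNO2, 40 °C
Reagents that add atoms: none
Why: Brønsted acid-catalysed dehydrative Friedel–Crafts-type alkylation of a cyclic 1,3-dicarbonyl enol by a π-activated alcohol; ionisation is assisted by the 4-methoxy group through C4=C3, the only ring CH of 3 (C6, dimedone-like) attacks the exocyclic carbon so that the pyranone π-system is restored, and any O-alkylation is reversible under the ionising conditions, so the C-alkylated product should accumulate.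

Step 6
Reactants: 10 2-acetyl-3,5-dihydroxy-6-{[4-methoxy-2-oxo-6-(2-oxopentyl)-2H-pyran-3-yl]methyl}-4,4-dimethylcyclohexa-2,5-dien-1-one
Product: 12 2-acetyl-6-[(3-butanoyl-2,4-dihydroxy-6-methoxyphenyl)methyl]-3,5-dihydroxy-4,4-dimethylcyclohexa-2,5-dien-1-one (target), via ring-opened methyl enoate 11 (not isolated)
Conditions: Mg(OMe)2 (8 equiv), MeOH, 65 °C, N2; then 1 M HCl, 0 °C
Reagents that add atoms: none
Why: Mg(OMe)2 first converts ring B and the lateral methylene into magnesium enolates, then methoxide adds to the lactone carbonyl (pyranone C2) and the ring opens to the (2E)-enoate 11, whose 5,7-diketone is held as a six-membered magnesium chelate. The central carbon of that chelate (future ring A C1) attacks the ester carbonyl (future C6) in a 6-exo-trig Claisen condensation, methoxide leaves, and enolisation of the keto tautomer of 12 gives the aromatic ring; the closest known reaction type is the Mg(OMe)2-mediated conversion of 6-(2-oxoalkyl)-4-methoxy-2-pyranones into 2,6-dihydroxy-4-methoxyphenyl ketones. The selectivity needed is Claisen acylation over the aldol mode and over O-cyclisation: the aldol mode is excluded because the only carbon that could serve it (C2 of 11) is a fully substituted enol-ether carbon, the E geometry inherited from the pyranone keeps the ester and the diketone chain cis, and chelation favours C- over O-acylation of the diketonate. O-Acylation by the ring B enolate and re-closure to 10 are reversible in methanol with methoxide, whereas aromatisation to the chelated ortho-hydroxyaryl ketone is not, so the equilibria should drain to 12. The regiochemistry of ring A follows from connectivity alone: the pyranone 4-OMe becomes the C4 methyl ether para to the butanoyl group, the C3 substituent becomes the C5 bridge, and the two lactone oxygens become the C2 and C6 hydroxyls. No stereocentre is formed; ring B is a spectator as its magnesium dienolate, and the bridge of 10 cannot fragment because the pyranone has no free enol from which a quinone methide could form.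

## Compound list

1 | 2,4,6-trihydroxyacetophenone | CC(=O)c1c(O)cc(O)cc1O | starting material
2 | 3-methyl-2,4,6-trihydroxyacetophenone | CC(=O)c1c(O)cc(O)c(C)c1O | intermediate
3 | 2-acetyl-3,5-dihydroxy-4,4-dimethylcyclohexa-2,5-dien-1-one (acetylfilicinic acid) | CC(=O)C1=C(O)C(C)(C)C(O)=CC1=O | intermediate
4 | 4-methoxy-6-methyl-2H-pyran-2-one | COC1=CC(=O)OC(C)=C1 | starting material
5 | 3-bromo-4-methoxy-6-methyl-2H-pyran-2-one | COC1=C(Br)C(=O)OC(C)=C1 | intermediate
6 | 3-(hydroxymethyl)-4-methoxy-6-methyl-2H-pyran-2-one | COC1=C(CO)C(=O)OC(C)=C1 | intermediate
7 | N-methoxy-N-methylbutanamide | CCCC(=O)N(C)OC | starting material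
8 | O,C-dilithio derivative of 6 (lithium alkoxide, lithiated at the 6-methyl carbon) | COC1=C(CO[Li])C(=O)OC(C[Li])=C1 | intermediate
9 | 3-(hydroxymethyl)-4-methoxy-6-(2-oxopentyl)-2H-pyran-2-one | CCCC(=O)CC1=CC(OC)=C(CO)C(=O)O1 | intermediate
10 | 2-acetyl-3,5-dihydroxy-6-{[4-methoxy-2-oxo-6-(2-oxopentyl)-2H-pyran-3-yl]methyl}-4,4-dimethylcyclohexa-2,5-dien-1-one | CCCC(=O)CC1=CC(OC)=C(CC2=C(O)C(C)(C)C(O)=C(C(C)=O)C2=O)C(=O)O1 | intermediate
11 | methyl (2E)-2-[(5-acetyl-2,4-dihydroxy-3,3-dimethyl-6-oxocyclohexa-1,4-dien-1-yl)methyl]-3-methoxy-5,7-dioxodec-2-enoate (present as its magnesium chelate) | COC(=O)/C(CC1=C(O)C(C)(C)C(O)=C(C(C)=O)C1=O)=C(/OC)CC(=O)CC(=O)CCC | intermediate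
12 | 2-acetyl-6-[(3-butanoyl-2,4-dihydroxy-6-methoxyphenyl)methyl]-3,5-dihydroxy-4,4-dimethylcyclohexa-2,5-dien-1-one | CCCC(=O)c1c(O)cc(OC)c(CC2=C(O)C(C)(C)C(O)=C(C(C)=O)C2=O)c1O | target

## Step count and risk assessment

Total step count: 6. Longest linear sequence: 5 steps (steps 2 to 6, from 4 to 12); step 1 supplies 3 for the convergent step 5.

Least certain steps:

Step 6 (key step). The ester carbon of 11 is hindered by the α-substituent and deactivated as a vinylogous carbonate, so ring opening and C-acylation may be slow. Prolonged heating in base would then expose the newly formed ring A phenoxide to retro-Michael cleavage and recombination of the bridge, which scrambles the two halves, and reversible O-acylation by the ring B enolate may also hold material back. The fallback builds ring A before the bridge exists. It sets out from 4, which is acylated at its methyl group with 7 (LiN(iPr)2, THF, −78 °C) to give 4-methoxy-6-(2-oxopentyl)-2H-pyran-2-one F1. This unhindered pyranone is recyclised with Mg(OMe)2 in methanol to 1-(2,6-dihydroxy-4-methoxyphenyl)butan-1-one F2 (the same structure as A1). F2 is then joined to 3 with aqueous formaldehyde in dilute aqueous KOH at 0 °C with short contact time and chromatographic removal of the symmetrical by-products. The fallback comes back to the route at 12.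

Step 5. Ionisation of the primary alcohol may be slow because the lactone carbonyl is cross-conjugated to the developing cation. The enol of the keto side chain of a second molecule of 9 could then capture the cation (self-condensation), or the neighbouring enol hydroxyl of ring B could displace the 4-methoxy group after coupling (cyclisation with loss of methanol). The fallback changes the order so that no enolisable side chain is present during bridge formation. It sets out from 6, which is coupled with 3 under the same acid catalysis to give 2-acetyl-3,5-dihydroxy-6-[(4-methoxy-6-methyl-2-oxo-2H-pyran-3-yl)methyl]-4,4-dimethylcyclohexa-2,5-dien-1-one F3. The polyanion of F3 (LiN(iPr)2, 4.5 equiv, THF with DMPU, −78 °C) is then acylated at the pyranone methyl group with 7. The fallback comes back to the route at 10.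

Step 4. The lithium alkoxide may aggregate and retard the second deprotonation, so that addition of the amide base or of the carbanion to the lactone carbonyl of unreacted material competes. The fallback avoids the dianion by inverting steps 3 and 4. It sets out from 5, which is lithiated at the methyl group (LiN(iPr)2, 1.2 equiv) and acylated with 7 to give 3-bromo-4-methoxy-6-(2-oxopentyl)-2H-pyran-2-one F4. F4 is then coupled with Bu3SnCH2OH and Pd(PPh3)4 as in step 3. The fallback comes back to the route at 9.

Step 3. Transmetalation of the hydroxymethyl group to a hindered, donor-substituted alkenylpalladium centre may be slow, so that protodebromination or butyl transfer takes over. The fallback introduces two carbons and removes one. It sets out from 5, which undergoes Stille coupling with Bu3SnCH=CH2 to give 3-ethenyl-4-methoxy-6-methyl-2H-pyran-2-one F5. Lemieux–Johnson cleavage (OsO4 cat., NaIO4, aqueous THF) gives 4-methoxy-6-methyl-2-oxo-2H-pyran-3-carbaldehyde F6, and Luche reduction (NaBH4, CeCl3·7H2O, MeOH, −20 °C) of F6 completes the sequence. The fallback comes back to the route at 6.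

## Further compounds

F1 | step 6 | 4-methoxy-6-(2-oxopentyl)-2H-pyran-2-one | CCCC(=O)CC1=CC(OC)=CC(=O)O1
F2 | step 6 | 1-(2,6-dihydroxy-4-methoxyphenyl)butan-1-one | CCCC(=O)c1c(O)cc(OC)cc1O
F3 | step 5 | 2-acetyl-3,5-dihydroxy-6-[(4-methoxy-6-methyl-2-oxo-2H-pyran-3-yl)methyl]-4,4-dimethylcyclohexa-2,5-dien-1-one | COC1=C(CC2=C(O)C(C)(C)C(O)=C(C(C)=O)C2=O)C(=O)OC(C)=C1
F4 | step 4 | 3-bromo-4-methoxy-6-(2-oxopentyl)-2H-pyran-2-one | CCCC(=O)CC1=CC(OC)=C(Br)C(=O)O1
F5 | step 3 | 3-ethenyl-4-methoxy-6-methyl-2H-pyran-2-one | COC1=C(C=C)C(=O)OC(C)=C1
F6 | step 3 | 4-methoxy-6-methyl-2-oxo-2H-pyran-3-carbaldehyde | COC1=C(C=O)C(=O)OC(C)=C1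
A1 | alternative 1 | 1-(2,6-dihydroxy-4-methoxyphenyl)butan-1-one | CCCC(=O)c1c(O)cc(OC)cc1O
A2 | alternative 1 | 6,6′-methylenebis(2-acetyl-3,5-dihydroxy-4,4-dimethylcyclohexa-2,5-dien-1-one) | CC(=O)C1=C(O)C(C)(C)C(O)=C(CC2=C(O)C(C)(C)C(O)=C(C(C)=O)C2=O)C1=O
A3 | alternative 1 | bis(3-butanoyl-2,4-dihydroxy-6-methoxyphenyl)methane | CCCC(=O)c1c(O)cc(OC)c(Cc2c(OC)cc(O)c(C(=O)CCC)c2O)c1O
A4 | alternative 2 | 4-[3-butanoyl-6-methoxy-2,4-bis(methoxymethoxy)phenyl]butan-2-one | CCCC(=O)c1c(OCOC)cc(OC)c(CCC(C)=O)c1OCOC
A5 | alternative 2 | methyl 7-[3-butanoyl-6-methoxy-2,4-bis(methoxymethoxy)phenyl]-2,2-dimethyl-3,5-dioxoheptanoate | COC(=O)C(C)(C)C(=O)CC(=O)CCc1c(OC)cc(OCOC)c(C(=O)CCC)c1OCOC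
A6 | alternative 2 | 6-{[3-butanoyl-6-methoxy-2,4-bis(methoxymethoxy)phenyl]methyl}-3,5-dihydroxy-4,4-dimethylcyclohexa-2,5-dien-1-one | CCCC(=O)c1c(OCOC)cc(OC)c(CC2=C(O)C(C)(C)C(O)=CC2=O)c1OCOC
A7 | alternative 3 | 1-{3-[(3-acetyl-2,4,6-trihydroxyphenyl)methyl]-2,6-dihydroxy-4-methoxyphenyl}butan-1-one | CCCC(=O)c1c(O)cc(OC)c(Cc2c(O)cc(O)c(C(C)=O)c2O)c1O
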